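**Strategy.** Everything rests on the C1–C10 bond of ring A. In eremophilane numbering the C8 carbonyl of ring B lies para to the quaternary C5, so ring B can be carried as a prochiral 4-alkyl-4-methylcyclohexa-2,5-dienone. One-electron reduction of a redox-active ester releases CO2 and a primary C1 radical, which adds 6-exo-trig to C10 of one enone arm: a single operation closes ring A, sets C5 and C10 (cis fusion) and keeps the C6=C7–C8=O enone for work at C7 and C9. The precursor is the N-acyloxyphthalimide of the dienone acid bearing the C4 methyl and a C3 silyl ether of 3-epi configuration, which is inverted after ring closure.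

Key step: step 9

**Remarks (chemistry assumptions)**
(a) Atom numbers are eremophilane numbers. TBS = tert-butyldimethylsilyl, TES = triethylsilyl, Ipc = isopinocampheyl.
(b) Stereochemical design. C1 must approach C10 perpendicular to the dienone plane. On the forming ring A the untouched arm (C6) is therefore axial and the angular methyl equatorial; the methyl is axial only with respect to ring B. A chair leading to the target's cis C4/C5 methyls has the C4 methyl axial. With the target's 3R,4R array the C3 oxygen would be axial too, 1,3-diaxial to C6, and the all-equatorial chair would lead to the wrong arm. The precursor is therefore built as the C3 epimer (3S,4R), whose silyloxy group is equatorial only on the way to the required arm. C3 is inverted directly after ring closure, before C7 and C9 are set: with 3R the bicycle has a strain-free conformer in which the C7 and C9 substituents are equatorial.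
(c) The visible-light photoredox variant of the reductive decarboxylation is used.

**Route**

Step 1
Reactants: 1 methyl 4-oxobutanoate; 2 (E)-but-2-ene
Product: 4 methyl (4S,5R)-4-hydroxy-5-methylhept-6-enoate, via (E)-crotylbis(isopinocampheyl)borane 3 (not isolated)
Conditions: 2, KOtBu, n-BuLi, THF, −78 → −45 °C; (+)-Ipc2BOMe, −78 °C; BF3·OEt2; then 1, −78 °C; NaBO3·4H2O, THF/H2O, rt
Reagents that add atoms: none
Why: Brown crotylboration: the (E)-crotylborane reacts through a closed chair (Zimmerman–Traxler) transition state, which turns the E geometry into the anti 4,5-relationship, and the isopinocampheyl groups of the (−)-α-pinene series direct addition to the re face of the unbranched aldehyde (4S,5R); the non-basic perborate work-up and immediate use of the alcohol limit γ-lactone formation.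

Step 2
Reactants: 4 methyl (4S,5R)-4-hydroxy-5-methylhept-6-enoate
Product: 5 methyl (4S,5R)-4-(TBSO)-5-methylhept-6-enoate
Conditions: TBSOTf, 2,6-lutidine, CH2Cl2, −78 °C
Reagents that add atoms: tert-butyldimethylsilyl trifluoromethanesulfonate, CC(C)(C)[Si](C)(C)OS(=O)(=O)C(F)(F)F
Why: Silyl triflate silylation at −78 °C is much faster than lactonisation and gives an ether that survives the acidic, basic and oxidative steps up to the ring closure; no stereocentre is touched.

Step 3
Reactants: 5 methyl (4S,5R)-4-(TBSO)-5-methylhept-6-enoate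
Product: 6 methyl (4S,5S)-4-(TBSO)-5-methyl-6-oxoheptanoate
Conditions: PdCl2 (10 mol%), CuCl, O2 (1 atm), DMF/H2O 7:1, rt
Reagents that add atoms: water, O
Why: Tsuji–Wacker oxidation: Markovnikov hydroxypalladation of the terminal alkene by water and β-hydride elimination give the methyl ketone, the copper chloride/oxygen couple returning the palladium to its divalent state, and the weakly acidic medium does not epimerise the α-methyl centre (the descriptor changes from 5R to 5S only through the priority rules).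

Step 4
Reactants: 6 methyl (4S,5S)-4-(TBSO)-5-methyl-6-oxoheptanoate
Product: 8 methyl (4S,5R)-4-(TBSO)-5,6-dimethyl-7-oxoheptanoate (both C6 epimers), via methyl enol ether 7 (not isolated)
Conditions: Ph3P(CH2OMe)Cl, KN(SiMe3)2, THF, 0 °C; 6, 0 °C → rt; then 1 M HCl, THF, rt
Reagents that add atoms: (methoxymethyl)triphenylphosphonium chloride, COC[P+](c1ccccc1)(c1ccccc1)c1ccccc1.[Cl-]; water, O
Why: Wittig methoxymethylenation followed by enol ether hydrolysis is the standard one-carbon homologation of a ketone to the α-branched aldehyde; the unstabilised ylide adds to the ketone faster than it deprotonates it or attacks the ester, and the new α-centre need not be controlled because it becomes the quaternary ring carbon.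

Step 5
Reactants: 8 methyl (4S,5R)-4-(TBSO)-5,6-dimethyl-7-oxoheptanoate; 9 methyl vinyl ketone
Product: 11 methyl (4S,5R)-4-(TBSO)-5-[(1RS)-1-methyl-4-oxocyclohex-2-en-1-yl]hexanoate, via pyrrolidine enamine 10 (not isolated)
Conditions: pyrrolidine, 4 Å MS, toluene, rt; 9, rt → 60 °C; then AcOH/NaOAc/H2O, 80 °C
Reagents that add atoms: none
Why: Stork enamine variant of the Robinson annulation: the enamine of the α-branched aldehyde adds to methyl vinyl ketone in a Michael reaction and buffered hydrolysis triggers the intramolecular aldol condensation to the 4,4-disubstituted cyclohexenone; the quaternary carbon forms without control, which is harmless because the next step makes it a non-stereogenic dienone carbon.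

Step 6
Reactants: 11 methyl (4S,5R)-4-(TBSO)-5-[(1RS)-1-methyl-4-oxocyclohex-2-en-1-yl]hexanoate
Product: 12 methyl (4S,5R)-4-(TBSO)-5-(1-methyl-4-oxocyclohexa-2,5-dien-1-yl)hexanoate
Conditions: DDQ, 1,4-dioxane, reflux
Reagents that add atoms: none
Why: DDQ dehydrogenation of a 4,4-disubstituted cyclohexenone: enolisation towards the only enolisable side and hydride abstraction give the cross-conjugated dienone, which cannot aromatise because the ring carbon C5 is quaternary, and the ring becomes symmetric so the epimer mixture converges.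

Step 7
Reactants: 12 methyl (4S,5R)-4-(TBSO)-5-(1-methyl-4-oxocyclohexa-2,5-dien-1-yl)hexanoate
Product: 13 (4S,5R)-4-(TBSO)-5-(1-methyl-4-oxocyclohexa-2,5-dien-1-yl)hexanoic acid
Conditions: LiOH, THF/H2O, 0 °C → rt; then 1 M HCl to pH 3
Reagents that add atoms: lithium hydroxide, [Li+].[OH-]
Why: Saponification of the unhindered methyl ester; the dienone carries no enolisable hydrogen and the silyl ether is stable to cold aqueous LiOH.

Step 8
Reactants: 13 (4S,5R)-4-(TBSO)-5-(1-methyl-4-oxocyclohexa-2,5-dien-1-yl)hexanoic acid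
Product: 14 1,3-dioxoisoindolin-2-yl (4S,5R)-4-(TBSO)-5-(1-methyl-4-oxocyclohexa-2,5-dien-1-yl)hexanoate
Conditions: N-hydroxyphthalimide, DIC, DMAP (cat.), CH2Cl2, rt
Reagents that add atoms: N-hydroxyphthalimide, ON1C(=O)c2ccccc2C1=O
Why: Carbodiimide (Steglich-type) coupling with N-hydroxyphthalimide gives the redox-active ester, the silyl ether at the γ-oxygen preventing lactonisation of the activated acid.

Step 9
Reactants: 14 1,3-dioxoisoindolin-2-yl (4S,5R)-4-(TBSO)-5-(1-methyl-4-oxocyclohexa-2,5-dien-1-yl)hexanoate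
Product: 15 (4aR,5R,6S,8aR)-6-(TBSO)-4a,5-dimethyl-4a,5,6,7,8,8a-hexahydronaphthalen-2(1H)-one (cis-fused; eremophilane 3S,4R,5R,10R)
Conditions: Ru(bpy)3(PF6)2 (2 mol%), Hantzsch ester (1.5 equiv), CH2Cl2 (0.01 M), 450 nm LEDs, rt
Reagents that add atoms: none
Why: The photoexcited ruthenium complex is reduced by the Hantzsch ester and passes one electron to the phthalimide ester, which fragments to phthalimide anion, CO2 and the primary C1 radical; this nucleophilic radical adds to the enone β-carbon C10 and the resulting C9 α-keto radical is quenched by hydrogen-atom transfer from the oxidised Hantzsch ester (or by reduction and protonation). The closest known reactions are the photoredox reductive decarboxylative Giese addition of N-acyloxyphthalimides and radical cyclisations onto 4,4-disubstituted cyclohexadienones. Ring A is closed in the 6-exo-trig mode. C10 is fixed by geometry, because the tether reaches only the dienone face that carries C4, so the new C1–C10 bond is syn to C4 and H10 ends up cis to the angular methyl (cis fusion), while C5 is fixed by which of the two diastereotopic enone arms is attacked. That arm selectivity is what the step needs: in the chair transition state the spectator arm is axial and the angular methyl equatorial on the forming ring, and only attack on the required arm lets the bulky 3S silyloxy group be equatorial, whereas attack on the other arm would force it axial and 1,3-diaxial to C6. The C4 methyl is axial in the favoured transition state, which costs little because an equatorial C4 methyl would instead be pressed against the C6–H of the spectator arm, and high dilution keeps hydrogen transfer to the uncyclised radical slow.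

Step 10
Reactants: 15 (4aR,5R,6S,8aR)-6-(TBSO)-4a,5-dimethyl-4a,5,6,7,8,8a-hexahydronaphthalen-2(1H)-one
Product: 16 (4aR,5R,6S,8aR)-6-hydroxy-4a,5-dimethyl-4a,5,6,7,8,8a-hexahydronaphthalen-2(1H)-one
Conditions: HF (48% aq.), MeCN, 0 °C → rt
Reagents that add atoms: none
Why: Fluoride cleaves the Si–O bond (strong Si–F bond) under acidic conditions to which the enone is inert, and no stereocentre is touched.

Step 11
Reactants: 16 (4aR,5R,6S,8aR)-6-hydroxy-4a,5-dimethyl-4a,5,6,7,8,8a-hexahydronaphthalen-2(1H)-one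
Product: 18 (4aR,5R,6R,8aR)-6-hydroxy-4a,5-dimethyl-4a,5,6,7,8,8a-hexahydronaphthalen-2(1H)-one, via inverted 4-nitrobenzoate 17 (not isolated)
Conditions: 4-O2NC6H4CO2H, PPh3, DIAD, toluene, 0 °C → rt; then K2CO3, MeOH, rt
Reagents that add atoms: 4-nitrobenzoic acid, OC(=O)c1ccc(cc1)[N+](=O)[O-]
Why: Mitsunobu reaction: the alkoxyphosphonium ion of the 3S alcohol is displaced by 4-nitrobenzoate with inversion (SN2), this acid being the standard partner for hindered secondary alcohols and the departure being helped by relief of the 1,3-diaxial contact with the angular methyl in the reacting conformer; mild methanolysis then frees the 3R alcohol without affecting the enone.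

Step 12
Reactants: 18 (4aR,5R,6R,8aR)-6-hydroxy-4a,5-dimethyl-4a,5,6,7,8,8a-hexahydronaphthalen-2(1H)-one
Product: 19 (4aR,5R,6R,8aR)-4a,5-dimethyl-6-(TESO)-4a,5,6,7,8,8a-hexahydronaphthalen-2(1H)-one
Conditions: TESCl, imidazole, CH2Cl2, 0 °C → rt
Reagents that add atoms: chlorotriethylsilane, CC[Si](Cl)(CC)CC
Why: Routine silylation of the secondary alcohol; the triethylsilyl ether survives the enolate, iodination, coupling and hydride steps yet can later be removed in the presence of a tert-butyldimethylsilyl ether.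

Step 13
Reactants: 19 (4aR,5R,6R,8aR)-4a,5-dimethyl-6-(TESO)-4a,5,6,7,8,8a-hexahydronaphthalen-2(1H)-one
Product: 20 (1R,4aR,5R,6R,8aS)-1-hydroxy-4a,5-dimethyl-6-(TESO)-4a,5,6,7,8,8a-hexahydronaphthalen-2(1H)-one
Conditions: NaN(SiMe3)2, THF, −78 °C; 2-(phenylsulfonyl)-3-phenyloxaziridine, −78 °C; NH4Cl (aq.)
Reagents that add atoms: 2-(phenylsulfonyl)-3-phenyloxaziridine, O=S(=O)(c1ccccc1)N1OC1c1ccccc1
Why: Only C9 can be deprotonated (C5 is quaternary, so there is no γ-hydrogen), and the sodium dienolate is hydroxylated by the oxaziridine (Davis oxidation) on the convex face of the cis-fused bicycle, anti to C1 at the neighbouring ring-fusion carbon, which places the 9-hydroxyl cis to H10 and the angular methyl (9R), the equatorial and also the more stable epimer.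

Step 14
Reactants: 20 (1R,4aR,5R,6R,8aS)-1-hydroxy-4a,5-dimethyl-6-(TESO)-4a,5,6,7,8,8a-hexahydronaphthalen-2(1H)-one
Product: 21 (1R,4aR,5R,6R,8aS)-1-(TBSO)-4a,5-dimethyl-6-(TESO)-4a,5,6,7,8,8a-hexahydronaphthalen-2(1H)-one
Conditions: TBSOTf, 2,6-lutidine, CH2Cl2, 0 °C
Reagents that add atoms: tert-butyldimethylsilyl trifluoromethanesulfonate, CC(C)(C)[Si](C)(C)OS(=O)(=O)C(F)(F)F
Why: Silyl triflate silylation protects the hindered α-ketol oxygen so that only O3 is acylated later; no stereocentre is touched.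

Step 15
Reactants: 21 (1R,4aR,5R,6R,8aS)-1-(TBSO)-4a,5-dimethyl-6-(TESO)-4a,5,6,7,8,8a-hexahydronaphthalen-2(1H)-one
Product: 22 (1R,4aR,5R,6R,8aS)-1-(TBSO)-3-iodo-4a,5-dimethyl-6-(TESO)-4a,5,6,7,8,8a-hexahydronaphthalen-2(1H)-one
Conditions: I2, pyridine, CH2Cl2, 0 °C → rt
Reagents that add atoms: iodine, II
Why: α-Iodination of an enone by the iodine–pyridine addition–elimination sequence (Baylis–Hillman-type conjugate addition of pyridine, iodination of the enolate, loss of pyridine), which marks C7 for C–C coupling and is known to work on 4,4-disubstituted cyclohexenones.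

Step 16
Reactants: 22 (1R,4aR,5R,6R,8aS)-1-(TBSO)-3-iodo-4a,5-dimethyl-6-(TESO)-4a,5,6,7,8,8a-hexahydronaphthalen-2(1H)-one; 23 isopropenylboronic acid pinacol ester
Product: 24 (1R,4aR,5R,6R,8aS)-1-(TBSO)-4a,5-dimethyl-3-(prop-1-en-2-yl)-6-(TESO)-4a,5,6,7,8,8a-hexahydronaphthalen-2(1H)-one
Conditions: 23, Pd(dppf)Cl2 (5 mol%), K3PO4, 1,4-dioxane/H2O, 60 °C
Reagents that add atoms: none
Why: Suzuki–Miyaura coupling: oxidative addition of zerovalent palladium into the activated C7–I bond, transmetallation from the alkenylboronate and reductive elimination install the isopropenyl group with its double bond position fixed.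

Step 17
Reactants: 24 (1R,4aR,5R,6R,8aS)-1-(TBSO)-4a,5-dimethyl-3-(prop-1-en-2-yl)-6-(TESO)-4a,5,6,7,8,8a-hexahydronaphthalen-2(1H)-one
Product: 25 (1R,3R,4aR,5R,6R,8aS)-1-(TBSO)-4a,5-dimethyl-3-(prop-1-en-2-yl)-6-(TESO)octahydronaphthalen-2(1H)-one
Conditions: [(Ph3P)CuH]6 (0.4 equiv), THF/benzene, H2O (2 equiv), 0 °C → rt
Reagents that add atoms: none
Why: Conjugate reduction with the copper hydride hexamer delivers hydride to C6 and spares the isolated alkene, and protonation of the copper dienolate at the α-carbon C7, from the axial direction of the strain-free conformer and in agreement with the thermodynamic preference, gives the equatorial isopropenyl group cis to the angular methyl (7R) as the β,γ-unsaturated ketone.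

Step 18
Reactants: 25 (1R,3R,4aR,5R,6R,8aS)-1-(TBSO)-4a,5-dimethyl-3-(prop-1-en-2-yl)-6-(TESO)octahydronaphthalen-2(1H)-one
Product: 26 (1R,3R,4aR,5R,6R,8aS)-1-(TBSO)-6-hydroxy-4a,5-dimethyl-3-(prop-1-en-2-yl)octahydronaphthalen-2(1H)-one
Conditions: PPTS (cat.), MeOH/CH2Cl2, 0 °C
Reagents that add atoms: none
Why: Acid-catalysed methanolysis removes the triethylsilyl ether far faster than the bulkier and less basic α-keto tert-butyldimethylsilyl ether, and the mild acid does not move the isopropenyl double bond.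

Step 19
Reactants: 27 (R)-pent-4-en-2-ol; 28 angelic acid
Product: 30 (R)-pent-4-en-2-yl (Z)-2-methylbut-2-enoate, via angelic 2,4,6-trichlorobenzoic anhydride 29 (not isolated)
Conditions: 28, 2,4,6-Cl3C6H2COCl, Et3N, toluene, rt; then 27, toluene, 80 °C
Reagents that add atoms: none
Why: Mixed-anhydride (Yamaguchi-type) acylation carried out without DMAP is the established way to make angelates without Z to E isomerisation to the tiglate, and acylation on oxygen leaves the R carbinol centre unchanged.

Step 20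
Reactants: 30 (R)-pent-4-en-2-yl (Z)-2-methylbut-2-enoate; 31 acrylic acid
Product: 32 (2E,5R)-5-{[(Z)-2-methylbut-2-enoyl]oxy}hex-2-enoic acid
Conditions: 31 (3 equiv), second-generation Hoveyda–Grubbs catalyst RuCl2(H2IMes)(=CH-C6H4-2-OiPr) (5 mol%), CH2Cl2, 40 °C
Reagents that add atoms: none
Why: Olefin cross-metathesis of a terminal alkene with acrylic acid gives the E-configured enoic acid with loss of ethylene, while the trisubstituted electron-poor angelate double bond does not take part.

Step 21
Reactants: 26 (1R,3R,4aR,5R,6R,8aS)-1-(TBSO)-6-hydroxy-4a,5-dimethyl-3-(prop-1-en-2-yl)octahydronaphthalen-2(1H)-one; 32 (2E,5R)-5-{[(Z)-2-methylbut-2-enoyl]oxy}hex-2-enoic acid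
Product: 34 9-O-TBS ether of the target, via mixed anhydride 33 (not isolated)
Conditions: 32, 2,4,6-Cl3C6H2COCl, Et3N, toluene, rt; then 26, DMAP, toluene, rt
Reagents that add atoms: none
Why: Yamaguchi esterification: the mixed anhydride of the enoic acid is attacked at the less hindered carbonyl by the equatorial C3 hydroxyl under DMAP catalysis, with retention at C3 because the C–O bond is not broken, the C9 oxygen being silylated.

Step 22
Reactants: 34 9-O-TBS ether of the target
Product: 35 CNP0210874.1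
Conditions: HF·pyridine, pyridine, THF, 0 °C → rt
Reagents that add atoms: none
Why: Buffered HF·pyridine removes the last silyl ether under weakly acidic conditions, which avoids base-induced migration of the isopropenyl double bond into conjugation, epimerisation at C7 or C9 and elimination in the side chain.

**Compound list**

1 | methyl 4-oxobutanoate | COC(=O)CCC=O | starting material
2 | (E)-but-2-ene | C/C=C/C | starting material
3 | (E)-crotylbis(isopinocampheyl)borane, (−)-α-pinene series | C/C=C/CB([C@H]1C[C@H]2C[C@@H]([C@@H]1C)C2(C)C)[C@H]1C[C@H]2C[C@@H]([C@@H]1C)C2(C)C | intermediate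
4 | methyl (4S,5R)-4-hydroxy-5-methylhept-6-enoate | COC(=O)CC[C@H](O)[C@@H](C=C)C | intermediate
5 | methyl (4S,5R)-4-(tert-butyldimethylsilyloxy)-5-methylhept-6-enoate | COC(=O)CC[C@H](O[Si](C)(C)C(C)(C)C)[C@@H](C=C)C | intermediate
6 | methyl (4S,5S)-4-(tert-butyldimethylsilyloxy)-5-methyl-6-oxoheptanoate | COC(=O)CC[C@H](O[Si](C)(C)C(C)(C)C)[C@@H](C(C)=O)C | intermediate
7 | methyl (4S,5R)-4-(tert-butyldimethylsilyloxy)-7-methoxy-5,6-dimethylhept-6-enoate (E/Z mixture) | COC(=O)CC[C@H](O[Si](C)(C)C(C)(C)C)[C@@H](C(C)=COC)C | intermediate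
8 | methyl (4S,5R)-4-(tert-butyldimethylsilyloxy)-5,6-dimethyl-7-oxoheptanoate (both C6 epimers) | COC(=O)CC[C@H](O[Si](C)(C)C(C)(C)C)[C@@H](C(C)C=O)C | intermediate
9 | methyl vinyl ketone | C=CC(C)=O | starting material
10 | methyl (4S,5R)-4-(tert-butyldimethylsilyloxy)-5,6-dimethyl-7-(pyrrolidin-1-yl)hept-6-enoate | COC(=O)CC[C@H](O[Si](C)(C)C(C)(C)C)[C@@H](C(C)=CN1CCCC1)C | intermediate
11 | methyl (4S,5R)-4-(tert-butyldimethylsilyloxy)-5-[(1RS)-1-methyl-4-oxocyclohex-2-en-1-yl]hexanoate | COC(=O)CC[C@H](O[Si](C)(C)C(C)(C)C)[C@@H](C1(C)CCC(=O)C=C1)C | intermediate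
12 | methyl (4S,5R)-4-(tert-butyldimethylsilyloxy)-5-(1-methyl-4-oxocyclohexa-2,5-dien-1-yl)hexanoate | COC(=O)CC[C@H](O[Si](C)(C)C(C)(C)C)[C@@H](C1(C)C=CC(=O)C=C1)C | intermediate
13 | (4S,5R)-4-(tert-butyldimethylsilyloxy)-5-(1-methyl-4-oxocyclohexa-2,5-dien-1-yl)hexanoic acid | OC(=O)CC[C@H](O[Si](C)(C)C(C)(C)C)[C@@H](C1(C)C=CC(=O)C=C1)C | intermediate
14 | 1,3-dioxoisoindolin-2-yl (4S,5R)-4-(tert-butyldimethylsilyloxy)-5-(1-methyl-4-oxocyclohexa-2,5-dien-1-yl)hexanoate | O=C(CC[C@H](O[Si](C)(C)C(C)(C)C)[C@@H](C1(C)C=CC(=O)C=C1)C)ON1C(=O)c2ccccc2C1=O | intermediate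
15 | (4aR,5R,6S,8aR)-6-(tert-butyldimethylsilyloxy)-4a,5-dimethyl-4a,5,6,7,8,8a-hexahydronaphthalen-2(1H)-one | C1=C[C@@]2(C)[C@H](CC[C@H](O[Si](C)(C)C(C)(C)C)[C@@H]2C)CC1=O | intermediate
16 | (4aR,5R,6S,8aR)-6-hydroxy-4a,5-dimethyl-4a,5,6,7,8,8a-hexahydronaphthalen-2(1H)-one | C1=C[C@@]2(C)[C@H](CC[C@H](O)[C@@H]2C)CC1=O | intermediate
17 | (4aR,5R,6R,8aR)-4a,5-dimethyl-6-(4-nitrobenzoyloxy)-4a,5,6,7,8,8a-hexahydronaphthalen-2(1H)-one | C1=C[C@@]2(C)[C@H](CC[C@@H](OC(=O)c3ccc(cc3)[N+](=O)[O-])[C@@H]2C)CC1=O | intermediate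
18 | (4aR,5R,6R,8aR)-6-hydroxy-4a,5-dimethyl-4a,5,6,7,8,8a-hexahydronaphthalen-2(1H)-one | C1=C[C@@]2(C)[C@H](CC[C@@H](O)[C@@H]2C)CC1=O | intermediate
19 | (4aR,5R,6R,8aR)-4a,5-dimethyl-6-(triethylsilyloxy)-4a,5,6,7,8,8a-hexahydronaphthalen-2(1H)-one | C1=C[C@@]2(C)[C@H](CC[C@@H](O[Si](CC)(CC)CC)[C@@H]2C)CC1=O | intermediate
20 | (1R,4aR,5R,6R,8aS)-1-hydroxy-4a,5-dimethyl-6-(triethylsilyloxy)-4a,5,6,7,8,8a-hexahydronaphthalen-2(1H)-one | C1=C[C@@]2(C)[C@H](CC[C@@H](O[Si](CC)(CC)CC)[C@@H]2C)[C@@H](O)C1=O | intermediate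
21 | (1R,4aR,5R,6R,8aS)-1-(tert-butyldimethylsilyloxy)-4a,5-dimethyl-6-(triethylsilyloxy)-4a,5,6,7,8,8a-hexahydronaphthalen-2(1H)-one | C1=C[C@@]2(C)[C@H](CC[C@@H](O[Si](CC)(CC)CC)[C@@H]2C)[C@@H](O[Si](C)(C)C(C)(C)C)C1=O | intermediate
22 | (1R,4aR,5R,6R,8aS)-1-(tert-butyldimethylsilyloxy)-3-iodo-4a,5-dimethyl-6-(triethylsilyloxy)-4a,5,6,7,8,8a-hexahydronaphthalen-2(1H)-one | IC1=C[C@@]2(C)[C@H](CC[C@@H](O[Si](CC)(CC)CC)[C@@H]2C)[C@@H](O[Si](C)(C)C(C)(C)C)C1=O | intermediate
23 | isopropenylboronic acid pinacol ester | CC(=C)B1OC(C)(C)C(C)(C)O1 | starting material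
24 | (1R,4aR,5R,6R,8aS)-1-(tert-butyldimethylsilyloxy)-4a,5-dimethyl-3-(prop-1-en-2-yl)-6-(triethylsilyloxy)-4a,5,6,7,8,8a-hexahydronaphthalen-2(1H)-one | CC(=C)C1=C[C@@]2(C)[C@H](CC[C@@H](O[Si](CC)(CC)CC)[C@@H]2C)[C@@H](O[Si](C)(C)C(C)(C)C)C1=O | intermediate
25 | (1R,3R,4aR,5R,6R,8aS)-1-(tert-butyldimethylsilyloxy)-4a,5-dimethyl-3-(prop-1-en-2-yl)-6-(triethylsilyloxy)octahydronaphthalen-2(1H)-one | C=C(C)[C@H]1C[C@@]2(C)[C@H](CC[C@@H](O[Si](CC)(CC)CC)[C@@H]2C)[C@@H](O[Si](C)(C)C(C)(C)C)C1=O | intermediate
26 | (1R,3R,4aR,5R,6R,8aS)-1-(tert-butyldimethylsilyloxy)-6-hydroxy-4a,5-dimethyl-3-(prop-1-en-2-yl)octahydronaphthalen-2(1H)-one | C=C(C)[C@H]1C[C@@]2(C)[C@H](CC[C@@H](O)[C@@H]2C)[C@@H](O[Si](C)(C)C(C)(C)C)C1=O | intermediate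
27 | (R)-pent-4-en-2-ol | C[C@@H](O)CC=C | starting material
28 | angelic acid, (Z)-2-methylbut-2-enoic acid | C/C=C(/C)C(=O)O | starting material
29 | (Z)-2-methylbut-2-enoic 2,4,6-trichlorobenzoic anhydride | C/C=C(/C)C(=O)OC(=O)c1c(Cl)cc(Cl)cc1Cl | intermediate
30 | (R)-pent-4-en-2-yl (Z)-2-methylbut-2-enoate | C=CC[C@@H](C)OC(=O)/C(C)=C\C | intermediate
31 | acrylic acid | C=CC(=O)O | starting material
32 | (2E,5R)-5-{[(Z)-2-methylbut-2-enoyl]oxy}hex-2-enoic acid | OC(=O)/C=C/C[C@@H](C)OC(=O)/C(C)=C\C | intermediate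
33 | mixed anhydride of 32 with 2,4,6-trichlorobenzoic acid | O=C(/C=C/C[C@@H](C)OC(=O)/C(C)=C\C)OC(=O)c1c(Cl)cc(Cl)cc1Cl | intermediate
34 | (3R,4R,5R,7R,9R,10S)-9-(tert-butyldimethylsilyloxy)-8-oxoeremophil-11-en-3-yl (2E,5R)-5-{[(Z)-2-methylbut-2-enoyl]oxy}hex-2-enoate | C=C(C)[C@H]1C[C@@]2(C)[C@H](CC[C@@H](OC(=O)/C=C/C[C@@H](C)OC(=O)/C(C)=C\C)[C@@H]2C)[C@@H](O[Si](C)(C)C(C)(C)C)C1=O | intermediate
35 | CNP0210874.1, (3R,4R,5R,7R,9R,10S)-9-hydroxy-8-oxoeremophil-11-en-3-yl (2E,5R)-5-{[(Z)-2-methylbut-2-enoyl]oxy}hex-2-enoate | C=C(C)[C@H]1C[C@@]2(C)[C@H](CC[C@@H](OC(=O)/C=C/C[C@@H](C)OC(=O)/C(C)=C\C)[C@@H]2C)[C@@H](O)C1=O | target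

**Count.** Total: 22 steps. Longest linear sequence: 20 steps (steps 1–18, then 21 and 22); the side-chain acid takes 2 steps (19 and 20).

**Steps most likely to fail, with fallbacks**

Step 9. What may go wrong: the primary radical is quenched by hydrogen-atom transfer before it closes the ring, or it discriminates too little between the two enone arms at room temperature. The fallback replaces the photoredox ester by a tin hydride chain at low temperature. It sets out from acid 13: iododecarboxylation (PhI(OAc)2, I2, visible light, CH2Cl2/cyclohexane) would give the primary iodide 4-[(2R,3S)-3-(tert-butyldimethylsilyloxy)-5-iodopentan-2-yl]-4-methylcyclohexa-2,5-dien-1-one F1. Slow addition of Bu3SnH to this iodide with Et3B/air initiation in toluene at −78 °C keeps the hydrogen donor scarce and the temperature low; the same 6-exo closure comes back to the route at 15.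

Step 11. What may go wrong: the activated alcohol undergoes elimination towards C2 or C4 instead of substitution, or the hindered centre reacts too slowly. The fallback is the nitrite inversion of a triflate (Lattrell–Dax reaction). It sets out from 16: Tf2O and pyridine in CH2Cl2 at −20 °C would give (4aR,5R,6S,8aR)-4a,5-dimethyl-6-(trifluoromethylsulfonyloxy)-4a,5,6,7,8,8a-hexahydronaphthalen-2(1H)-one F2. Tetrabutylammonium nitrite in DMF displaces the triflate with inversion to the oxygen-bound nitrite ester (4aR,5R,6R,8aR)-4a,5-dimethyl-6-(nitrosooxy)-4a,5,6,7,8,8a-hexahydronaphthalen-2(1H)-one F3, which is hydrolysed on aqueous work-up and comes back to the route at 18.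

Step 17. What may go wrong: 1,2-reduction of the hindered carbonyl competes, or the dienolate is protonated at the isopropenyl terminus, which gives the conjugated isopropylidene ketone. The fallback builds the isopropenyl group by aldol addition and dehydration instead of coupling and reduction; it sets out from 21 and bypasses 22 and 24. Hydrogenation (H2, Pd/C, EtOAc) would give the saturated ketone (1R,4aR,5R,6R,8aS)-1-(tert-butyldimethylsilyloxy)-4a,5-dimethyl-6-(triethylsilyloxy)octahydronaphthalen-2(1H)-one F4. Its kinetic enolate at the C7 methylene (LiN(iPr)2, THF, −78 °C, then ZnCl2 and acetone) gives the aldol (1R,3R,4aR,5R,6R,8aS)-1-(tert-butyldimethylsilyloxy)-3-(2-hydroxypropan-2-yl)-4a,5-dimethyl-6-(triethylsilyloxy)octahydronaphthalen-2(1H)-one F5 with the new group equatorial. Syn-dehydration towards a methyl group with the Burgess reagent (toluene, 50 °C) comes back to the route at 25.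

**Further compounds**

F1 | step 9 | 4-[(2R,3S)-3-(tert-butyldimethylsilyloxy)-5-iodopentan-2-yl]-4-methylcyclohexa-2,5-dien-1-one | ICC[C@H](O[Si](C)(C)C(C)(C)C)[C@@H](C1(C)C=CC(=O)C=C1)C
F2 | step 11 | (4aR,5R,6S,8aR)-4a,5-dimethyl-6-(trifluoromethylsulfonyloxy)-4a,5,6,7,8,8a-hexahydronaphthalen-2(1H)-one | C1=C[C@@]2(C)[C@H](CC[C@H](OS(=O)(=O)C(F)(F)F)[C@@H]2C)CC1=O
F3 | step 11 | (4aR,5R,6R,8aR)-4a,5-dimethyl-6-(nitrosooxy)-4a,5,6,7,8,8a-hexahydronaphthalen-2(1H)-one | C1=C[C@@]2(C)[C@H](CC[C@@H](ON=O)[C@@H]2C)CC1=O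
F4 | step 17 | (1R,4aR,5R,6R,8aS)-1-(tert-butyldimethylsilyloxy)-4a,5-dimethyl-6-(triethylsilyloxy)octahydronaphthalen-2(1H)-one | C1C[C@@]2(C)[C@H](CC[C@@H](O[Si](CC)(CC)CC)[C@@H]2C)[C@@H](O[Si](C)(C)C(C)(C)C)C1=O
F5 | step 17 | (1R,3R,4aR,5R,6R,8aS)-1-(tert-butyldimethylsilyloxy)-3-(2-hydroxypropan-2-yl)-4a,5-dimethyl-6-(triethylsilyloxy)octahydronaphthalen-2(1H)-one | CC(C)(O)[C@H]1C[C@@]2(C)[C@H](CC[C@@H](O[Si](CC)(CC)CC)[C@@H]2C)[C@@H](O[Si](C)(C)C(C)(C)C)C1=O
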